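**Retrosynthetic overview**

1. Numbering follows the cadinane skeleton: ring A = C1–C2–C3–C4(C15)=C5–C6; ring B = C1–C10(C14)–C9–C8–C7–C6; C11(C13)–C12 on C7. The target comes from triol 20 by formylation and acetylation, and C3 is set by convex-face reduction of ring A enone 18.
2. Key disconnection C3–C4: C3 is an allylic carbinol carbon bonded to the vinylic C4 of the only ring A alkene (C4=C5, cis inside the ring), the retron of an alkenyl-metal addition to an aldehyde. Ring A is closed by a Nozaki–Hiyama–Kishi reaction on a ring B that carries a CH2CHO arm on C1 and a (Z)-2-iodoprop-1-enyl arm on C6, held cis and gauche because A(1,3) strain with the exocyclic C7=C11 bond keeps the C6 arm axial.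
3. Both arms come from one temporary cis-fused δ-lactone ring (C5(=O)–O–C3 across C1/C6): reduction to the lactol, Stork–Zhao olefination at C5, oxidation at C3.
4. The lactone comes from an intramolecular γ-acylation (vinylogous Dieckmann) of a carvone-derived dienone. The C8=C7–C11=C12 diene of that dienone gives the (E)-C7=C11–CH2OH unit by s-cis 1,4-hydroboration.
5. (S)-Carvone is mapped onto ring B plus C11–C14, not onto the carveol-like ring A. Its single stereocenter (future C7) directs C1 and is then erased. Ring order: ring B (from carvone), temporary lactone ring, ring A (key step).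

Key step: step 13

Remark: β is the face of H-1, H-6 and the C14 methyl group, α the face of both acetoxy groups; C10 is drawn throughout in its final 10β-methyl configuration because it stays epimerisable until step 6 and is fixed under the equilibrating conditions of step 5; the C3 carbinol of 17 is drawn as the expected 3β epimer, but steps 14 and 15 make the route independent of that outcome.

**Route**

Step 1
Reactants: 1 (S)-(+)-carvone
Product: 2 (2R,3R,5S)-2-methyl-5-(prop-1-en-2-yl)-3-vinylcyclohexan-1-one
Conditions: CH2=CHMgBr (1.5 equiv), CuBr·SMe2 (10 mol %), THF, −40 °C; aq. NH4Cl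
Reagents that add atoms: vinylmagnesium bromide, C=C[Mg]Br
Why: Copper-catalysed conjugate addition of the vinyl Grignard reagent should take place by axial attack on the enone anti to the isopropenyl group on the future C7, so the single carvone stereocenter sets C1 (vinyl α, H-1 β), while C10 is formed on protonation and remains correctable.

Step 2
Reactants: 2 vinyl ketone
Product: 4 (2R,3R,5S)-3-(2-hydroxyethyl)-2-methyl-5-(prop-1-en-2-yl)cyclohexan-1-one, via alkyl catecholboronate 3 (not isolated)
Conditions: catecholborane (1.2 equiv), RhCl(PPh3)3 (2 mol %), THF, 0 °C to rt; then H2O2, aq. NaOH, 0 °C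
Reagents that add atoms: hydrogen peroxide, OO
Why: Rhodium-catalysed hydroboration with catecholborane is anti-Markovnikov and prefers the monosubstituted vinyl group over the 1,1-disubstituted isopropenyl group and over the ketone, and oxidation of the C–B bond with retention should give the primary C3 alcohol without touching a stereocenter.

Step 3
Reactants: 4 keto alcohol
Product: 5 methyl carbonate of 4
Conditions: ClCO2Me, pyridine, CH2Cl2, 0 °C
Reagents that add atoms: methyl chloroformate, COC(=O)Cl
Why: Acylation of the primary alcohol with the chloroformate (carbonate formation) attaches the carbon that will become C5 through the C3 oxygen, a temporary tether that step 10 later opens.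

Step 4
Reactants: 5 methyl carbonate
Product: 7 dienone carbonate, via lithium enolate 6 (not isolated)
Conditions: LiN(i-Pr)2, THF, −78 °C; then PhS(Cl)=N-t-Bu, −78 °C
Reagents that add atoms: none
Why: Kinetic deprotonation at the less substituted α-carbon C8 followed by Mukaiyama dehydrogenation of the lithium enolate with N-tert-butylbenzenesulfinimidoyl chloride (attack at sulfur, then syn-elimination across C8–C7) should give the C8=C7 enone conjugated with the isopropenyl group, which erases the carvone stereocenter after it has set C1 and makes C6 the acidic γ-position.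

Step 5
Reactants: 7 dienone carbonate
Product: 8 cis-fused lactone dienone
Conditions: KOt-Bu (2.2 equiv), THF/t-BuOH, 0 °C to rt; aq. NH4Cl
Reagents that add atoms: none
Why: Proposed new method: under equilibrating alkoxide conditions the enone should be deprotonated at C6 to the extended dienolate, whose γ-carbon is the only nucleophilic site that the C1-tethered carbonate can reach productively through a six-membered transition state (the α-carbon C8 and the enolate oxygen lie across the ring, and acylation at the α′-carbon C10 gives a non-enolisable β-keto lactone that alkoxide reopens), so acyl substitution with loss of methoxide should give the δ-lactone, driven by deprotonation of the vinylogous β-keto lactone product; the closest known reaction types are the Dieckmann condensation, the acylation of ketone enolates by tethered carbonates and γ-selective vinylogous Claisen reactions, and the new C6 stereocenter is set cis to the C1 arm by axial attack on the dienolate from the face of the tether and reinforced, like the trans C10 methyl group, by equilibration of these acidic positions.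

Step 6
Reactants: 8 lactone dienone
Product: 9 9α-allylic alcohol
Conditions: NaBH4, CeCl3·7H2O, MeOH, −78 °C
Reagents that add atoms: none
Why: Luche reduction (1,2-selective hydride addition to the enone) should occur by axial attack from the β face, anti to the axial H-10, giving the equatorial 9α-alcohol trans to the C14 methyl group and leaving the lactone untouched.

Step 7
Reactants: 9 allylic alcohol
Product: 10 9-O-tert-butyldimethylsilyl ether
Conditions: t-BuMe2SiCl, imidazole, DMF, rt
Reagents that add atoms: tert-butyldimethylsilyl chloride, CC(C)(C)[Si](C)(C)Cl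
Why: Imidazole-promoted silyl ether formation masks the C9 oxygen for the nickel, hydride and ylide steps that follow.

Step 8
Reactants: 10 silyl ether diene
Product: 12 (E)-allylic alcohol, via allylboronate 11 (not isolated)
Conditions: HBpin (1.2 equiv), Ni(cod)2 (5 mol %), PCy3 (5 mol %), toluene, rt; then H2O2, pH 7 phosphate buffer, THF, 0 °C
Reagents that add atoms: hydrogen peroxide, OO
Why: Nickel-catalysed 1,4-hydroboration of the 1,3-diene proceeds through an s-cis η4-diene complex and an anti-π-allylnickel intermediate, so hydride should go to C8 and boron to the unhindered C12 terminus with C12 cis to C8 across the new tetrasubstituted C7=C11 bond ((E) by CIP), and oxidation of the allylboronate with retention gives the primary allylic alcohol.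

Step 9
Reactants: 12 allylic alcohol
Product: 13 9,12-bis(tert-butyldimethylsilyl) ether
Conditions: t-BuMe2SiCl, imidazole, DMF, rt
Reagents that add atoms: tert-butyldimethylsilyl chloride, CC(C)(C)[Si](C)(C)Cl
Why: Silyl ether formation at the primary allylic alcohol keeps C12 inert until the end.

Step 10
Reactants: 13 lactone
Product: 14 lactol
Conditions: i-Bu2AlH (1.1 equiv), CH2Cl2, −78 °C; aq. potassium sodium tartrate
Reagents that add atoms: none
Why: Partial reduction of the δ-lactone with the aluminium hydride at low temperature stops at the tetrahedral aluminium hemiacetal, which gives the lactol on work-up (C5 at the aldehyde level, C3 as the latent alcohol).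

Step 11
Reactants: 14 lactol
Product: 15 (Z)-alkenyl iodide alcohol
Conditions: EtPPh3I, n-BuLi, THF, 0 °C; I2, −78 °C; NaN(SiMe3)2, −20 °C; then 14, −78 to −20 °C
Reagents that add atoms: ethyltriphenylphosphonium iodide, CC[P+](c1ccccc1)(c1ccccc1)c1ccccc1.[I-]; iodine, II
Why: In this Stork–Zhao olefination (a Wittig reaction) the open hydroxy aldehyde form of the lactol should react with the α-iodo ylide under kinetic control to give the (Z)-2-iodoalkene with iodine cis to C6, the geometry that places the future C3–C4 bond inside ring A, while C6 stays axial next to the C7=C11 bond.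

Step 12
Reactants: 15 alkenyl iodide alcohol
Product: 16 alkenyl iodide aldehyde
Conditions: Dess–Martin periodinane, CH2Cl2, 0 °C to rt
Reagents that add atoms: none
Why: Dess–Martin oxidation converts the primary C3 alcohol into the aldehyde under non-basic conditions that leave the alkenyl iodide and the axial C6 stereocenter untouched.

Step 13
Reactants: 16 alkenyl iodide aldehyde
Product: 17 cis-fused cadinadienol (3β-OH expected)
Conditions: CrCl2 (6 equiv), NiCl2 (2 mol %), DMSO, rt, high dilution
Reagents that add atoms: none
Why: Zerovalent nickel, formed in situ from NiCl2 and CrCl2, inserts into the C4–I bond with retention, transmetalation gives the alkenyl species of trivalent chromium, and this adds to the C3 aldehyde through a closed four-centre transition state. The closest known reaction type is the intramolecular Nozaki–Hiyama–Kishi coupling of (Z)-alkenyl iodides with aldehydes to give cyclohex-2-en-1-ols. Ring A is closed in a 6-exo-trig mode (carbonyl oxygen exocyclic), and the preset (Z)-geometry of the iodide becomes the endocyclic C4=C5 bond. The only new stereocenter, C3, is under substrate control: the chromium alkoxide is expected on the convex β face of the emerging cis-decalin (3β-OH), the opposite of what the target needs, so this centre is deliberately not relied on and both epimers are converged through enone 18 in steps 14 and 15. The step needs chemoselective activation of the alkenyl iodide beside an enolisable aldehyde, two silyl ethers and a tetrasubstituted alkene, which the mild non-basic divalent chromium medium provides, and it needs ring closure to outrun intermolecular coupling, which high dilution and the substrate secure: A(1,3) strain from the exocyclic C7=C11 bond holds the C6 alkenyl arm axial and gauche to the equatorial C1 acetaldehyde arm.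

Step 14
Reactants: 17 allylic alcohol
Product: 18 ring A enone
Conditions: Dess–Martin periodinane, CH2Cl2, 0 °C
Reagents that add atoms: none
Why: Dess–Martin oxidation of the allylic alcohol gives the ring A enone and thereby merges both C3 epimers into one compound.

Step 15
Reactants: 18 enone
Product: 19 3α-allylic alcohol
Conditions: NaBH4, CeCl3·7H2O, MeOH, −78 °C
Reagents that add atoms: none
Why: Luche reduction should deliver hydride in a 1,2-sense to C3 from the convex β face of the cis-decalin, away from the axial C1–C10 bond, giving the pseudoaxial 3α (3R) alcohol.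

Step 16
Reactants: 19 bis-silyl ether
Product: 20 3α,9α,12-triol
Conditions: n-Bu4NF, THF, rt
Reagents that add atoms: none
Why: Fluoride-mediated desilylation cleaves both Si–O bonds and releases the C9 and C12 hydroxyl groups without affecting a stereocenter.

Step 17
Reactants: 20 triol
Product: 21 12-formate diol
Conditions: HCO2H (1.05 equiv), N,N′-dicyclohexylcarbodiimide, DMAP (5 mol %), CH2Cl2, −20 °C
Reagents that add atoms: formic acid, O=CO
Why: Carbodiimide-mediated esterification (Steglich type) with one equivalent of formic acid at low temperature should acylate the unhindered primary allylic C12 hydroxyl in preference to the hindered secondary C3 and C9 hydroxyls.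

Step 18
Reactants: 21 12-formate diol
Product: 22 target, 3α,9α-diacetoxy-12-formyloxycadina-4,7(11)E-diene
Conditions: Ac2O, pyridine, DMAP (cat.), CH2Cl2, rt
Reagents that add atoms: acetic anhydride, CC(=O)OC(C)=O
Why: Acetylation of the two remaining secondary alcohols under nucleophilic catalysis completes the target without disturbing the formate.

**Compound list**

1 | (S)-(+)-carvone, (5S)-2-methyl-5-(prop-1-en-2-yl)cyclohex-2-en-1-one | CC1=CC[C@@H](CC1=O)C(C)=C | starting material
2 | (2R,3R,5S)-2-methyl-5-(prop-1-en-2-yl)-3-vinylcyclohexan-1-one (vinyl on future C1, trans to isopropenyl and to methyl) | C=C[C@@H]1[C@@H](C)C(=O)C[C@@H](C(C)=C)C1 | intermediate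
3 | alkyl catecholboronate: 2-[2-(2-methyl-3-oxo-5-(prop-1-en-2-yl)cyclohexyl)ethyl]-1,3,2-benzodioxaborole, ring stereocenters as in 2 | c1ccc2OB(CC[C@@H]3[C@@H](C)C(=O)C[C@@H](C(C)=C)C3)Oc2c1 | intermediate
4 | (2R,3R,5S)-3-(2-hydroxyethyl)-2-methyl-5-(prop-1-en-2-yl)cyclohexan-1-one | OCC[C@@H]1[C@@H](C)C(=O)C[C@@H](C(C)=C)C1 | intermediate
5 | methyl carbonate of 4 (C3–O–CO2Me) | COC(=O)OCC[C@@H]1[C@@H](C)C(=O)C[C@@H](C(C)=C)C1 | intermediate
6 | lithium enolate of 5 (C8=C9–OLi) | COC(=O)OCC[C@@H]1[C@@H](C)C(O[Li])=C[C@@H](C(C)=C)C1 | intermediate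
7 | dienone carbonate: 5,6-trans-5-[2-(methoxycarbonyloxy)ethyl]-6-methyl-3-(prop-1-en-2-yl)cyclohex-2-en-1-one | COC(=O)OCC[C@@H]1[C@@H](C)C(=O)C=C(C(C)=C)C1 | intermediate
8 | cis-fused lactone dienone: 5-methyl-8-(prop-1-en-2-yl)-4,4a,5,8a-tetrahydro-1H-isochromene-1,6(3H)-dione, H-4a/H-8a cis, methyl trans to C4 (cadinane: lactone C5(=O)–O–C3, C9 ketone, C7=C8) | O=C1OCC[C@@H]2[C@@H](C)C(=O)C=C(C(C)=C)[C@@H]21 | intermediate
9 | 9α-allylic alcohol of 8 (OH trans to the methyl group) | O=C1OCC[C@@H]2[C@@H](C)[C@H](O)C=C(C(C)=C)[C@@H]21 | intermediate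
10 | 9-O-tert-butyldimethylsilyl ether of 9 | O=C1OCC[C@@H]2[C@@H](C)[C@H](O[Si](C)(C)C(C)(C)C)C=C(C(C)=C)[C@@H]21 | intermediate
11 | (E)-allylboronate: C12–Bpin, C7=C11, C8H2, otherwise as 10 | O=C1OCC[C@@H]2[C@@H](C)[C@H](O[Si](C)(C)C(C)(C)C)C/C(=C(/C)CB3OC(C)(C)C(C)(C)O3)[C@@H]21 | intermediate
12 | (E)-allylic alcohol: C12–OH cis to C8 across C7=C11, lactone and 9α-OTBS retained | O=C1OCC[C@@H]2[C@@H](C)[C@H](O[Si](C)(C)C(C)(C)C)C/C(=C(/C)CO)[C@@H]21 | intermediate
13 | 9,12-bis(tert-butyldimethylsilyl) ether of 12 | O=C1OCC[C@@H]2[C@@H](C)[C@H](O[Si](C)(C)C(C)(C)C)C/C(=C(/C)CO[Si](C)(C)C(C)(C)C)[C@@H]21 | intermediate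
14 | lactol (C5 hemiacetal, both anomers) from 13 | OC1OCC[C@@H]2[C@@H](C)[C@H](O[Si](C)(C)C(C)(C)C)C/C(=C(/C)CO[Si](C)(C)C(C)(C)C)[C@@H]21 | intermediate
15 | ring B with 1α-(2-hydroxyethyl), 6α-[(Z)-2-iodoprop-1-enyl], 9α-OTBS, 10β-methyl and (E)-7(11)-ene-12-OTBS | OCC[C@@H]1[C@@H](C)[C@H](O[Si](C)(C)C(C)(C)C)C/C(=C(/C)CO[Si](C)(C)C(C)(C)C)[C@@H]1/C=C(/C)I | intermediate
16 | aldehyde of 15 (C3 = CHO) | O=CC[C@@H]1[C@@H](C)[C@H](O[Si](C)(C)C(C)(C)C)C/C(=C(/C)CO[Si](C)(C)C(C)(C)C)[C@@H]1/C=C(/C)I | intermediate
17 | 9α,12-bis(tert-butyldimethylsilyloxy)cadina-4,7(11)E-dien-3β-ol (3S), cis-fused | O[C@H]1C[C@@H]2[C@@H](C)[C@H](O[Si](C)(C)C(C)(C)C)C/C(=C(/C)CO[Si](C)(C)C(C)(C)C)[C@@H]2C=C1C | intermediate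
18 | 9α,12-bis(tert-butyldimethylsilyloxy)cadina-4,7(11)E-dien-3-one | O=C1C[C@@H]2[C@@H](C)[C@H](O[Si](C)(C)C(C)(C)C)C/C(=C(/C)CO[Si](C)(C)C(C)(C)C)[C@@H]2C=C1C | intermediate
19 | 9α,12-bis(tert-butyldimethylsilyloxy)cadina-4,7(11)E-dien-3α-ol (3R) | O[C@@H]1C[C@@H]2[C@@H](C)[C@H](O[Si](C)(C)C(C)(C)C)C/C(=C(/C)CO[Si](C)(C)C(C)(C)C)[C@@H]2C=C1C | intermediate
20 | cadina-4,7(11)E-diene-3α,9α,12-triol (1S,3R,6S,9R,10R) | O[C@@H]1C[C@@H]2[C@@H](C)[C@H](O)C/C(=C(/C)CO)[C@@H]2C=C1C | intermediate
21 | 12-formyloxycadina-4,7(11)E-diene-3α,9α-diol | O[C@@H]1C[C@@H]2[C@@H](C)[C@H](O)C/C(=C(/C)COC=O)[C@@H]2C=C1C | intermediate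
22 | 3α,9α-diacetoxy-12-formyloxycadina-4,7(11)E-diene (1S,3R,6S,9R,10R) | CC(=O)O[C@@H]1C[C@@H]2[C@@H](C)[C@H](OC(C)=O)C/C(=C(/C)COC=O)[C@@H]2C=C1C | target

**Step count and risks**

Total step count: 18. Longest linear sequence: 18 steps (1 to 22).

Steps most likely to fail:

Step 5 (Proposed new method). Acylation at the α′-carbon C10, or attack of alkoxide on the carbonate with loss of the tether and oxa-Michael addition of the freed C3 alkoxide, may outrun γ-acylation, and control of the ring fusion may be incomplete. The fallback uses known chemistry and sets out from 7. Methanolysis of the carbonate (K2CO3, MeOH) should give dienone alcohol F1. Silylation with t-BuMe2SiOTf/Et3N should give the extended bis-silyl dienol ether F2 (C9=C8–C7=C6). A vinylogous Mukaiyama reaction with HC(OMe)3 and BF3·OEt2 at −78 °C, γ-selective for electronic reasons, should give γ-dimethoxymethyl enone F3. Pyridinium p-toluenesulfonate in MeOH should then remove the primary silyl group, exchange the acetal onto the C3 oxygen and equilibrate C6, giving cis-fused cyclic methyl acetal F4. Oxidation of the cyclic acetal with CrO3/H2SO4 in acetone returns to the route at 8.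

Step 8. Competing 1,2-hydroboration of the isopropenyl group, sluggish reaction of the hindered trisubstituted diene, or nickel insertion into the allylic C9–O bond may erode the regio- and geometric control. The fallback sets out from 10 and changes metal and element. Palladium-catalysed 1,4-hydrosilylation with HSiCl3 (PdCl2(PhCN)2, PPh3), which delivers hydrogen and silicon cis through an anti-π-allylpalladium intermediate, followed by ethanolysis (EtOH, Et3N) should give allyltriethoxysilane F5. Tamao oxidation (H2O2, KF, KHCO3) returns to the route at 12.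

Step 13. Protodeiodination of the alkenylchromium intermediate, or reductive consumption and enolisation of the aldehyde, may outrun ring closure. The fallback sets out from 15 and avoids both the aldehyde and the carbinol stereocenter. Oxidation with catalytic TEMPO and PhI(OAc)2 in MeCN/H2O should give carboxylic acid F6. Coupling with MeNHOMe·HCl using N-(3-dimethylaminopropyl)-N′-ethylcarbodiimide hydrochloride and Et3N should give Weinreb amide F7. Iodine–lithium exchange with t-BuLi (THF, −78 °C) and intramolecular acyl substitution by the alkenyllithium should close ring A directly to the enone, returning to the route at 18 and bypassing steps 13 and 14.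

Further compounds
F1 | step 5 | dienone alcohol, 5,6-trans-5-(2-hydroxyethyl)-6-methyl-3-(prop-1-en-2-yl)cyclohex-2-en-1-one | OCC[C@@H]1[C@@H](C)C(=O)C=C(C(C)=C)C1
F2 | step 5 | bis-silyl dienol ether (C3–OTBS, C9(OTBS)=C8–C7=C6) | CC(C)(C)[Si](C)(C)OCC[C@@H]1[C@@H](C)C(O[Si](C)(C)C(C)(C)C)=CC(C(C)=C)=C1
F3 | step 5 | γ-dimethoxymethyl enone (CH(OMe)2 on C6, C6 epimers, C3–OTBS) | CC(C)(C)[Si](C)(C)OCC[C@@H]1[C@@H](C)C(=O)C=C(C(C)=C)C1C(OC)OC
F4 | step 5 | cis-fused cyclic methyl acetal (C5H(OMe)–O–C3 across C1/C6, C9 ketone, C7=C8) | COC1OCC[C@@H]2[C@@H](C)C(=O)C=C(C(C)=C)[C@@H]21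
F5 | step 8 | (E)-allyltriethoxysilane (C12–Si(OEt)3, C7=C11, otherwise as 10) | O=C1OCC[C@@H]2[C@@H](C)[C@H](O[Si](C)(C)C(C)(C)C)C/C(=C(/C)C[Si](OCC)(OCC)OCC)[C@@H]21
F6 | step 13 | carboxylic acid of 15 (C3 = CO2H) | OC(=O)C[C@@H]1[C@@H](C)[C@H](O[Si](C)(C)C(C)(C)C)C/C(=C(/C)CO[Si](C)(C)C(C)(C)C)[C@@H]1/C=C(/C)I
F7 | step 13 | Weinreb amide of F6 (C3 = C(=O)N(OMe)Me) | CON(C)C(=O)C[C@@H]1[C@@H](C)[C@H](O[Si](C)(C)C(C)(C)C)C/C(=C(/C)CO[Si](C)(C)C(C)(C)C)[C@@H]1/C=C(/C)I
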